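**Assumptions (one line):** The target is the trans (1S,2R) isomer exactly as in the given SMILES. 6-Bromovanillin and (R)-danshensu (free acid or sodium salt) are treated as purchasable.

## Retrosynthetic overview
1. The target hydroxy-enal comes from the 2,3-bis(hydroxymethyl) diol by chemoselective MnO2 oxidation of the conjugated CH2OH. The diol comes from DIBAL reduction of the diester. The diester comes from Pd-mediated removal of the C5 bromine blocker and the O-allyl group.
2. The only ring is the dihydronaphthalene. It is formed by an electrochemical dehydrogenative cyclization of the benzylic C1–H onto C8a–H of an (E)-α-alkylcinnamate, which sets the trans C1 centre.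
3. The cinnamate comes from a Horner–Wadsworth–Emmons (HWE) olefination of O-allyl-6-bromovanillin with a phosphonoacetate. The phosphonoacetate carbon is attached by SN2 inversion at the triflate of (R)-danshensu dimethyl ether, so the danshensu carbinol carbon becomes C2.
4. The bromine at C5 blocks the site para to the 8-OMe so that ring closure occurs at C8a, next to the OMe.

## Route

**Step 1**
Reactants: 1 (6-bromovanillin, 2-bromo-4-hydroxy-5-methoxybenzaldehyde); 2 (allyl bromide)
Product: 3 (4-(allyloxy)-2-bromo-5-methoxybenzaldehyde)
Conditions: allyl bromide, K2CO3, acetone, reflux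
Reagents that add atoms: allyl bromide, C=CCBr
Why: Williamson O-allylation masks the phenol, since the allyl group is removable later under Pd(0) without touching the rest of the molecule.

**Step 2**
Reactants: 4 ((R)-danshensu, (2R)-3-(3,4-dihydroxyphenyl)-2-hydroxypropanoic acid); 5 (MeI)
Product: 6 (methyl (R)-3-(3,4-dimethoxyphenyl)-2-hydroxypropanoate)
Conditions: MeI (4 equiv), K2CO3, acetone, reflux
Reagents that add atoms: MeI, CI
Why: The carboxylate and the two acidic phenols are alkylated while the less acidic secondary alcohol is untouched, and the carbinol stereocentre is not involved.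

**Step 3**
Reactants: 6; 7 (triflic anhydride)
Product: 8 (methyl (R)-3-(3,4-dimethoxyphenyl)-2-(trifluoromethylsulfonyloxy)propanoate)
Conditions: Tf2O, 2,6-lutidine, CH2Cl2, −78 → −40 °C; used crude at once
Reagents that add atoms: Tf2O, O=S(=O)(OS(=O)(=O)C(F)(F)F)C(F)(F)F
Why: It converts the α-hydroxy ester into an α-triflyloxy ester, a leaving group suited to clean SN2 inversion.

**Step 4**
Reactants: 8; 9 (trimethyl phosphonoacetate)
Product: 10 (methyl (2S)-3-(3,4-dimethoxyphenyl)-2-[1-(methoxycarbonyl)-1-(dimethoxyphosphoryl)methyl]propanoate; C3 epimeric mixture)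
Conditions: 9, NaH (1.5 equiv), THF, −20 °C → rt; add 8
Reagents that add atoms: trimethyl phosphonoacetate, COC(=O)CP(=O)(OC)OC
Why: SN2 displacement of the α-triflate by a stabilised carbanion goes with inversion, which converts the (R)-carbinol into the C2 stereocentre of the target; the C3 epimers converge in the next step.

**Step 5**
Reactants: 10; 3
Product: 11 (methyl (2R,E)-3-[4-(allyloxy)-2-bromo-5-methoxyphenyl]-2-[(R)-1-(methoxycarbonyl)-2-(3,4-dimethoxyphenyl)ethyl]acrylate)
Conditions: LiCl, DBU, MeCN, 0 °C → rt
Reagents that add atoms: none
Why: Masamune–Roush HWE olefination gives the trisubstituted (E)-cinnamate, with the aryl group trans to the ester and therefore cis to C2, as ring closure requires; the C2 centre is not touched.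

**Step 6**
Reactants: 11
Product: 12 (dimethyl (1S,2R)-7-(allyloxy)-5-bromo-1-(3,4-dimethoxyphenyl)-8-methoxy-1,2-dihydronaphthalene-2,3-dicarboxylate)
Conditions: undivided cell, graphite anode, Pt cathode, constant current (about 2.1 F/mol), nBu4NPF6 (0.1 M), HFIP/CH2Cl2 1:4, rt
Reagents that add atoms: none
Why: Proposed new method: anodic oxidation of the electron-rich veratryl ring (about 1.5 V, well below the bromo-alkoxy-cinnamate ring) gives a radical cation, which loses the benzylic C1–H and is oxidised again to a diarylmethyl-type cation in HFIP. The tethered C6–H of the cinnamate ring (C8a) attacks this cation 6-ring-closing, and the cathode releases H2, so the net reaction is a dehydrogenative C(sp3)–H/C(sp2)–H coupling. The bromine blocks the other ortho site (para to the OMe), forcing closure next to the OMe, and the half-chair transition state with a pseudo-axial aryl group (peri-OMe strain) puts Ar′ trans to the C2 ester, setting C1 as S. The closest known reactions are DDQ-mediated oxidative benzylic-cation cyclisations of dibenzylbutane lignans and anodic benzylic C–H functionalisation; this substrate class and this C8a-selective, Br-blocked closure to a 1-aryl-1,2-dihydronaphthalene are not reported.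

**Step 7**
Reactants: 12
Product: 13 (dimethyl (1S,2R)-1-(3,4-dimethoxyphenyl)-7-hydroxy-8-methoxy-1,2-dihydronaphthalene-2,3-dicarboxylate)
Conditions: Pd(OAc)2 (10 mol%), PPh3 (40 mol%), HCO2Na (5 equiv), DMF, 80 °C
Reagents that add atoms: none
Why: Pd–formate removes the allyl group (π-allyl transfer) and hydrodebrominates the aryl bromide, releasing the free 7-OH and restoring H at C5.

**Step 8**
Reactants: 13
Product: 14 ((1S,2R)-1-(3,4-dimethoxyphenyl)-2,3-bis(hydroxymethyl)-8-methoxy-1,2-dihydronaphthalen-7-ol)
Conditions: DIBAL-H (8 equiv), CH2Cl2, −78 → 0 °C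
Reagents that add atoms: none
Why: Hydride reduction takes both esters (saturated and conjugated, 1,2-addition) to the diol; C2 keeps its configuration because nothing here is enolisable.

**Step 9**
Reactants: 14
Product: 15 (vitekwangin B, (1S,2R)-7-hydroxy-1-(3,4-dimethoxyphenyl)-2-(hydroxymethyl)-8-methoxy-1,2-dihydronaphthalene-3-carbaldehyde)
Conditions: activated MnO2 (20 equiv), CH2Cl2, rt
Reagents that add atoms: none
Why: MnO2 oxidises only the conjugated cinnamyl-type CH2OH, leaving the saturated primary alcohol, which gives the enal and the free CH2OH of the target.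

## Compound list
1 | 6-bromovanillin | O=Cc1cc(OC)c(O)cc1Br | starting material
2 | allyl bromide | C=CCBr | starting material
3 | 4-(allyloxy)-2-bromo-5-methoxybenzaldehyde | O=Cc1cc(OC)c(OCC=C)cc1Br | intermediate
4 | (R)-danshensu | O=C(O)[C@H](O)Cc1ccc(O)c(O)c1 | starting material
5 | methyl iodide | CI | starting material
6 | methyl (R)-3-(3,4-dimethoxyphenyl)-2-hydroxypropanoate | COC(=O)[C@H](O)Cc1ccc(OC)c(OC)c1 | intermediate
7 | triflic anhydride | O=S(=O)(OS(=O)(=O)C(F)(F)F)C(F)(F)F | starting material
8 | methyl (R)-3-(3,4-dimethoxyphenyl)-2-(triflyloxy)propanoate | COC(=O)[C@H](OS(=O)(=O)C(F)(F)F)Cc1ccc(OC)c(OC)c1 | intermediate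
9 | trimethyl phosphonoacetate | COC(=O)CP(=O)(OC)OC | starting material
10 | phosphonate diester (C3 epimeric) | COC(=O)[C@@H](C(C(=O)OC)P(=O)(OC)OC)Cc1ccc(OC)c(OC)c1 | intermediate
11 | (E)-cinnamate diester | COC(=O)[C@@H](\C(C(=O)OC)=C/c1cc(OC)c(OCC=C)cc1Br)Cc1ccc(OC)c(OC)c1 | intermediate
12 | cyclised 5-bromo-7-allyloxy diester | COc1ccc([C@H]2c3c(c(Br)cc(OCC=C)c3OC)C=C(C(=O)OC)[C@@H]2C(=O)OC)cc1OC | intermediate
13 | 7-hydroxy diester | COc1ccc([C@H]2c3c(ccc(O)c3OC)C=C(C(=O)OC)[C@@H]2C(=O)OC)cc1OC | intermediate
14 | 2,3-bis(hydroxymethyl) diol | COc1ccc([C@H]2c3c(ccc(O)c3OC)C=C(CO)[C@@H]2CO)cc1OC | intermediate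
15 | vitekwangin B | COc1ccc([C@H]2c3c(ccc(O)c3OC)C=C(C=O)[C@@H]2CO)cc1OC | target

## Totals
Total steps: 9, of which step 1 is a parallel branch that makes the aldehyde. Longest linear sequence: 8 steps (4 → 6 → 8 → 10 → 11 → 12 → 13 → 14 → 15).

## Three steps most likely to fail
1. **Step 6 (new electrochemical cyclisation).** The product is easier to oxidise than the substrate and may over-oxidise to the naphthalene, or the cation may lose H+ to give a styrene. Fallback (known chemistry, different approach): oxidise C1 with DDQ in MeOH to the benzylic methyl ether, then close the ring in a separate Lewis-acid Friedel–Crafts step (BF3·OEt2 or TfOH), a polar two-stage aryltetralin-type closure.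
2. **Step 4 (SN2 at the β-aryl α-triflate).** Risks are E2 to the cinnamate, partial retention through a phenonium ion from the electron-rich aryl, and racemisation. Fallback: use a different chiral-pool source, Seebach alkylation of dimethyl malate (the enantiomer giving the (R)-2-benzylsuccinate) with veratryl chloride, then deoxygenation, then regioselective ester-enolate aldol with 3 and MsCl/DBU dehydration to give 11.
3. **Step 7 (Pd/formate debromination and deallylation).** The peri-hindered aryl bromide may react sluggishly, or the conjugated ester may be reduced or C2 epimerised at 80 °C. Fallback: deallylate separately with Pd(PPh3)4/K2CO3/MeOH, then do a radical hydrodebromination with (TMS)3SiH/AIBN, a radical instead of Pd–H pathway.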